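**Plan**
- Retrosynthetic cuts: the C15–O ester and C14–O acetate; the C11=C13 methylene (carried as CH2NMe2); C2–C3 (ring opening); C4=C5 (cross-metathesis); C6–C7 and C11–C13 (three-component step); C9–C10 (tosylate plus alkenylcuprate).
- Enabling feature: the trans-fused α-methylene-γ-butyrolactone (C7, C11, C12, O, C8, exocyclic C13) is a butenolide whose β-carbon C7 and α-carbon C11 each lack one carbon.
- Forward order: the C14–C10=C1–C2 unit (from but-2-yne-1,4-diol) is joined to C9 of an (R)-lactone, which is then dehydrogenated to the butenolide; allyl and CH2NMe2 are added (the lactone ring exists from the start, no ring closes); the allyl group is extended to C3/C15; the ten-membered ring closes at C2–C3 by allylic sulfone alkylation; desulfonylation, ester adjustment and unmasking follow.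
- Stereochemistry: C8 comes from the chiral-pool lactone; C7 is set trans to the C9 chain in the conjugate addition; the C1=C10 geometry comes from trans-hydroalumination/iodination; the C4=C5 geometry comes from thermodynamically E-selective cross-metathesis to an enal.

Key step: step 7

**Remarks on the chemistry (assumptions)**
- Germacrane numbering is used: ring C1–C10, lactone C11–C13 with O on C8, C14 on C10, C15 on C4. Abbreviations: TBDPS = tert-butyldiphenylsilyl, TBS = tert-butyldimethylsilyl, THP = oxan-2-yl, PMB = 4-methoxybenzyl.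
- Lactone 6 is taken as the commercial chiral-pool material; it is also the two-step diazotisation/reduction product of D-glutamic acid.
- The C9–C10 bond is made before the butenolide step, because a C9 halide or sulfonate cis to the CH2NMe2 group on the lactone would cyclise onto nitrogen.
- The THP acetal carbon is uncontrolled, so compounds 5 and 8–16 are epimer mixtures at that carbon; it is removed in step 8.
- From step 8 on, the dimethylamino group is kept protonated or in dilute cold solution whenever an alkylating agent or the ruthenium catalyst is present.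

**Route**

Step 1
Reactants: 1 but-2-yne-1,4-diol
Product: 2 4-(TBDPS-oxy)but-2-yn-1-ol
Conditions: TBDPSCl (1 equiv), imidazole, diol 1 in excess (4 equiv), DMF, 0 °C → rt
Reagents that add atoms: tert-butyl(chloro)diphenylsilane CC(C)(C)[Si](Cl)(c1ccccc1)c1ccccc1
Why: Statistical monosilylation (silyl ether formation) of a symmetrical diol used in excess should give mainly the mono-ether, the water-soluble excess diol being washed out.

Step 2
Reactants: 2 4-(TBDPS-oxy)but-2-yn-1-ol
Product: 4 (2Z)-4-(TBDPS-oxy)-3-iodobut-2-en-1-ol, via alkenylalanate 3 (not isolated)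
Conditions: NaAlH2(OCH2CH2OMe)2 (Red-Al, 1.1 equiv), THF, 0 °C; then I2, −78 → 0 °C; Rochelle salt/Na2S2O3 work-up
Reagents that add atoms: iodine II
Why: Hydroxyl-directed trans-hydroalumination of the propargylic alcohol places aluminium on the distal alkyne carbon (five-membered alkoxyalanate 3) and iodinolysis with retention gives the iodoalkene with iodine cis to the CH2OH carbon (C2), which fixes the C1=C10 geometry because C9 later takes the place of iodine.

Step 3
Reactants: 4 (2Z)-4-(TBDPS-oxy)-3-iodobut-2-en-1-ol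
Product: 5 tert-butyl{[(2Z)-2-iodo-4-(oxan-2-yloxy)but-2-en-1-yl]oxy}diphenylsilane
Conditions: 3,4-dihydro-2H-pyran, pyridinium 4-toluenesulfonate (cat.), CH2Cl2, rt
Reagents that add atoms: 3,4-dihydro-2H-pyran C1=COCCC1
Why: Acid-catalysed acetalisation (THP ether formation) protects the C2 oxygen, an acetal being chosen over a silyl ether because this oxygen lies cis to the future carbon–lithium bond where a silyl group could migrate from O to C.

Step 4
Reactants: 6 (R)-5-(hydroxymethyl)dihydrofuran-2(3H)-one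
Product: 7 [(2R)-5-oxooxolan-2-yl]methyl 4-methylbenzenesulfonate
Conditions: TsCl, pyridine, CH2Cl2, 0 °C → rt
Reagents that add atoms: 4-toluenesulfonyl chloride Cc1ccc(S(=O)(=O)Cl)cc1
Why: Sulfonylation of the primary alcohol turns C9 into an electrophile without touching the stereocentre C8.

Step 5
Reactants: 5 tert-butyl{[(2Z)-2-iodo-4-(oxan-2-yloxy)but-2-en-1-yl]oxy}diphenylsilane (2.2 equiv); 7 [(2R)-5-oxooxolan-2-yl]methyl 4-methylbenzenesulfonate
Product: 10 (5R)-5-[(2E)-2-(TBDPS-oxymethyl)-4-(THP-oxy)but-2-en-1-yl]oxolan-2-one, via alkenyllithium 8 (not isolated), via lithium dialkenylcuprate 9 (not isolated)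
Conditions: 5, t-BuLi (2 equiv per iodide), Et2O, −78 °C; CuBr·SMe2 (0.5 equiv per alkenyllithium), −78 → −40 °C; then 7, Et2O/THF, −40 → −15 °C; NH4Cl/NH3 work-up
Reagents that add atoms: none
Why: Iodine–lithium exchange with retention, formation of the Gilman-type dialkenylcuprate and SN2 displacement of the primary tosylate (a coupling known for this lactone tosylate with dialkylcuprates) should form C9–C10 with the alkene geometry intact, the lactone carbonyl being inert to the cuprate at low temperature.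

Step 6
Reactants: 10 (5R)-5-[(2E)-2-(TBDPS-oxymethyl)-4-(THP-oxy)but-2-en-1-yl]oxolan-2-one
Product: 12 (5S)-5-[(2E)-2-(TBDPS-oxymethyl)-4-(THP-oxy)but-2-en-1-yl]furan-2(5H)-one, via phenylselanyl lactone 11 (not isolated)
Conditions: LiN(i-Pr)2, THF, −78 °C; PhSeBr; NH4Cl work-up; crude selenide, 30% H2O2, pyridine, CH2Cl2, 0 °C → rt
Reagents that add atoms: none
Why: α-Selenenylation of the lactone enolate followed by oxidation and selenoxide syn-elimination gives the butenolide, only ring β-hydrogens being available and the γ-centre C8 being untouched (the descriptor changes from R to S only because the ring carbon gains priority).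

Step 7
Reactants: 12 (5S)-5-[(2E)-2-(TBDPS-oxymethyl)-4-(THP-oxy)but-2-en-1-yl]furan-2(5H)-one; 13 allylmagnesium bromide; 14 dimethylmethyleneammonium iodide
Product: 16 (3S,4R,5S)-5-[(2E)-2-(TBDPS-oxymethyl)-4-(THP-oxy)but-2-en-1-yl]-3-[(dimethylamino)methyl]-4-(prop-2-en-1-yl)oxolan-2-one, via silyl ketene acetal 15 (not isolated)
Conditions: 13 (1.5 equiv), CuBr·SMe2 (1.5 equiv), Me3SiCl (3 equiv), THF, −78 °C; then 12; then 14 (3 equiv, suspension in CH2Cl2), −78 °C → rt; NH4Cl/NH3 work-up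
Reagents that add atoms: none
Why: The allylcopper reagent (monovalent copper), activated by Me3SiCl, adds in conjugate fashion to the β-carbon C7 of butenolide 12 and the enolate is silylated to ketene acetal 15, which attacks the iminium carbon of 14 in a Mannich reaction at C11, so that C6–C7 and C11–C13 form in one flask. The closest known reaction type is the copper-mediated conjugate addition to 5-substituted butenolides with trapping of the lactone enolate by an iminium salt (tandem conjugate addition–Mannich reaction). No ring is closed; the lactone ring is already present and acts as a flat template. C7 is set by the single existing centre C8, whose C9 side chain shields one face so that the allyl group enters trans to it, and C11 is set by approach of the iminium ion anti to the new allyl group (all-trans), a centre that later becomes sp2. The step needs 1,4- over 1,2-addition, secured by the soft copper reagent with Me3SiCl at −78 °C, and 7,8-trans facial selectivity, secured by the C9 substituent; the trisubstituted C1=C10 alkene and the two ethers are spectators.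

Step 8
Reactants: 16 (3S,4R,5S)-5-[(2E)-2-(TBDPS-oxymethyl)-4-(THP-oxy)but-2-en-1-yl]-3-[(dimethylamino)methyl]-4-(prop-2-en-1-yl)oxolan-2-one
Product: 17 (3S,4R,5S)-5-[(2E)-2-(TBDPS-oxymethyl)-4-hydroxybut-2-en-1-yl]-3-[(dimethylamino)methyl]-4-(prop-2-en-1-yl)oxolan-2-one
Conditions: TsOH·H2O (1.3 equiv), MeOH, 0 °C → rt; NaHCO3 work-up
Reagents that add atoms: none
Why: Acid-catalysed transacetalisation to methanol removes the THP group while the amine sits as its ammonium salt and the TBDPS ether and γ-lactone are stable to these conditions.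

Step 9
Reactants: 17 (3S,4R,5S)-5-[(2E)-2-(TBDPS-oxymethyl)-4-hydroxybut-2-en-1-yl]-3-[(dimethylamino)methyl]-4-(prop-2-en-1-yl)oxolan-2-one
Product: 19 (3S,4R,5S)-5-[(2E)-2-(TBDPS-oxymethyl)-4-(phenylsulfonyl)but-2-en-1-yl]-3-[(dimethylamino)methyl]-4-(prop-2-en-1-yl)oxolan-2-one, via allylic bromide 18 (not isolated)
Conditions: MeSO3H (1.0 equiv), CH2Cl2; CBr4, PPh3, 0 °C; then PhSO2Na (4 equiv), DMF, rt; NaHCO3 work-up
Reagents that add atoms: sodium benzenesulfinate [Na+].[O-]S(=O)c1ccccc1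
Why: Appel bromination of the primary allylic alcohol and SN2 S-alkylation of the sulfinate give the allylic sulfone without allylic transposition, the amine being held as its ammonium salt so that it cannot be alkylated by bromide 18.

Step 10
Reactants: 20 2-methylidenepropane-1,3-diol
Product: 21 2-(TBS-oxymethyl)prop-2-en-1-ol
Conditions: NaH (1.0 equiv), THF, 0 °C; TBSCl (1.0 equiv), rt
Reagents that add atoms: tert-butyl(chloro)dimethylsilane CC(C)(C)[Si](C)(C)Cl
Why: Monosilylation of a symmetrical diol through its sparingly soluble monosodium alkoxide should favour the mono-ether.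

Step 11
Reactants: 21 2-(TBS-oxymethyl)prop-2-en-1-ol
Product: 22 2-(TBS-oxymethyl)prop-2-enal
Conditions: MnO2 (excess), CH2Cl2, rt
Reagents that add atoms: none
Why: Allylic oxidation with MnO2 converts the primary allylic alcohol to the 2-substituted acrolein without over-oxidation.

Step 12
Reactants: 19 (3S,4R,5S)-5-[(2E)-2-(TBDPS-oxymethyl)-4-(phenylsulfonyl)but-2-en-1-yl]-3-[(dimethylamino)methyl]-4-(prop-2-en-1-yl)oxolan-2-one; 22 2-(TBS-oxymethyl)prop-2-enal (4 equiv)
Product: 23 (3S,4R,5S)-4-[(2E)-3-formyl-4-(TBS-oxy)but-2-en-1-yl]-5-[(2E)-2-(TBDPS-oxymethyl)-4-(phenylsulfonyl)but-2-en-1-yl]-3-[(dimethylamino)methyl]oxolan-2-one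
Conditions: MeSO3H (1.05 equiv), second-generation Hoveyda–Grubbs catalyst RuCl2(=CH-C6H4-2-O-i-Pr)(H2IMes) (10 mol%), CH2Cl2, 40 °C; NaHCO3 work-up
Reagents that add atoms: none
Why: Olefin cross-metathesis between the monosubstituted allyl alkene and the 2-substituted acrolein should give the trisubstituted enal with the formyl group (C3) trans to C6 as the thermodynamically preferred isomer, which sets the C4=C5 geometry, while the hindered trisubstituted C1=C10 alkene stays out of the reaction and the ammonium salt spares the ruthenium catalyst.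

Step 13
Reactants: 23 (3S,4R,5S)-4-[(2E)-3-formyl-4-(TBS-oxy)but-2-en-1-yl]-5-[(2E)-2-(TBDPS-oxymethyl)-4-(phenylsulfonyl)but-2-en-1-yl]-3-[(dimethylamino)methyl]oxolan-2-one
Product: 24 (3S,4R,5S)-4-[(2Z)-3-(hydroxymethyl)-4-(TBS-oxy)but-2-en-1-yl]-5-[(2E)-2-(TBDPS-oxymethyl)-4-(phenylsulfonyl)but-2-en-1-yl]-3-[(dimethylamino)methyl]oxolan-2-one
Conditions: NaBH4, CeCl3·7H2O, MeOH, −40 °C
Reagents that add atoms: none
Why: Luche 1,2-reduction of the enal gives the C3 allylic alcohol without touching the γ-lactone or moving the double bond (the descriptor changes to Z by priority only).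

Step 14
Reactants: 24 (3S,4R,5S)-4-[(2Z)-3-(hydroxymethyl)-4-(TBS-oxy)but-2-en-1-yl]-5-[(2E)-2-(TBDPS-oxymethyl)-4-(phenylsulfonyl)but-2-en-1-yl]-3-[(dimethylamino)methyl]oxolan-2-one
Product: 25 (3S,4R,5S)-4-[(2E)-3-(bromomethyl)-4-(TBS-oxy)but-2-en-1-yl]-5-[(2E)-2-(TBDPS-oxymethyl)-4-(phenylsulfonyl)but-2-en-1-yl]-3-[(dimethylamino)methyl]oxolan-2-one
Conditions: MsCl, 2,4,6-trimethylpyridine, LiBr, THF/DMF, 0 °C; cold aqueous wash, solution dried, kept dilute and used at once
Reagents that add atoms: lithium bromide [Li+].[Br-]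
Why: Mesylation and in-situ SN2 displacement by bromide give the primary allylic bromide without transposition, and the product is not concentrated because the free amine would be alkylated intermolecularly.

Step 15
Reactants: 25 (3S,4R,5S)-4-[(2E)-3-(bromomethyl)-4-(TBS-oxy)but-2-en-1-yl]-5-[(2E)-2-(TBDPS-oxymethyl)-4-(phenylsulfonyl)but-2-en-1-yl]-3-[(dimethylamino)methyl]oxolan-2-one
Product: 26 (1(10)E,4Z,7R,8S,11S)-15-(TBS-oxy)-14-(TBDPS-oxy)-13-(dimethylamino)-2-(phenylsulfonyl)germacra-1(10),4-dien-12,8-olide (C9 cis to C2, C3 trans to C6, epimers at C2)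
Conditions: slow addition of 25 to NaN(SiMe3)2 (1.15 equiv), THF, −78 → −20 °C, final concentration about 0.002 M
Reagents that add atoms: none
Why: Intramolecular alkylation of the allylic sulfone carbanion (the sulfone CH2 is several pKa units more acidic than the lactone α-hydrogen) at the primary allylic bromide under high dilution should close the ten-membered ring by forming C2–C3, with α-attack favoured because the γ-carbon C10 is fully substituted; the new centre at C2 is removed in the next step.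

Step 16
Reactants: 26 (1(10)E,4Z,7R,8S,11S)-15-(TBS-oxy)-14-(TBDPS-oxy)-13-(dimethylamino)-2-(phenylsulfonyl)germacra-1(10),4-dien-12,8-olide
Product: 27 (1(10)E,4Z,7R,8S,11S)-15-(TBS-oxy)-14-(TBDPS-oxy)-13-(dimethylamino)germacra-1(10),4-dien-12,8-olide
Conditions: sodium amalgam Na(Hg) (6%), Na2HPO4, MeOH/THF, −20 °C
Reagents that add atoms: none
Why: Reductive desulfonylation by electron transfer should replace the sulfonyl group by hydrogen, protonation of the allyl anion at the less substituted terminus C2 keeping the trisubstituted C1=C10 alkene, and the buffered methanol leaves the lactone intact.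

Step 17
Reactants: 27 (1(10)E,4Z,7R,8S,11S)-15-(TBS-oxy)-14-(TBDPS-oxy)-13-(dimethylamino)germacra-1(10),4-dien-12,8-olide
Product: 28 (1(10)E,4Z,7R,8S,11S)-14-(TBDPS-oxy)-13-(dimethylamino)-15-hydroxygermacra-1(10),4-dien-12,8-olide
Conditions: HF·pyridine, pyridine, THF, 0 °C → rt
Reagents that add atoms: none
Why: Buffered fluoride desilylation cleaves the primary TBS ether much faster than the primary TBDPS ether, freeing only the C15 hydroxyl.

Step 18
Reactants: 29 2-(bromomethyl)prop-2-enoic acid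
Product: 30 2-[(PMB-oxy)methyl]prop-2-enoic acid
Conditions: 4-methoxybenzyl alcohol (2.2 equiv), NaH (3.2 equiv), THF, 0 °C → rt; then 1 M HCl
Reagents that add atoms: 4-methoxybenzyl alcohol COc1ccc(CO)cc1
Why: Williamson-type etherification of the allylic bromide of the acrylate carboxylate by the alkoxide (direct or addition–elimination, both giving the same product) installs the protected hydroxymethyl group.

Step 19
Reactants: 28 (1(10)E,4Z,7R,8S,11S)-14-(TBDPS-oxy)-13-(dimethylamino)-15-hydroxygermacra-1(10),4-dien-12,8-olide; 30 2-[(PMB-oxy)methyl]prop-2-enoic acid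
Product: 31 (1(10)E,4Z,7R,8S,11S)-14-(TBDPS-oxy)-13-(dimethylamino)-15-({2-[(PMB-oxy)methyl]prop-2-enoyl}oxy)germacra-1(10),4-dien-12,8-olide
Conditions: EDC·HCl, DMAP (cat.), CH2Cl2, 0 °C → rt
Reagents that add atoms: none
Why: Steglich esterification acylates the primary allylic C15 alcohol under mild conditions that the lactone, the amine and the acrylate tolerate.

Step 20
Reactants: 31 (1(10)E,4Z,7R,8S,11S)-14-(TBDPS-oxy)-13-(dimethylamino)-15-({2-[(PMB-oxy)methyl]prop-2-enoyl}oxy)germacra-1(10),4-dien-12,8-olide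
Product: 33 (1(10)E,4Z,7R,8S,11S)-14-acetoxy-13-(dimethylamino)-15-({2-[(PMB-oxy)methyl]prop-2-enoyl}oxy)germacra-1(10),4-dien-12,8-olide, via C14 alcohol 32 (not isolated)
Conditions: Bu4NF, AcOH (1:1), THF, rt; then Ac2O, Et3N, DMAP (cat.), 0 °C → rt
Reagents that add atoms: acetic anhydride CC(=O)OC(C)=O
Why: Acetic-acid-buffered fluoride desilylation frees the C14 hydroxyl without base-induced damage to the acrylate, and in-situ acetylation installs the C14 acetate while the side-chain hydroxyl is still blocked as its PMB ether.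

Step 21
Reactants: 33 (1(10)E,4Z,7R,8S,11S)-14-acetoxy-13-(dimethylamino)-15-({2-[(PMB-oxy)methyl]prop-2-enoyl}oxy)germacra-1(10),4-dien-12,8-olide
Product: 35 (1(10)E,4Z,7R,8S)-14-acetoxy-15-({2-[(PMB-oxy)methyl]prop-2-enoyl}oxy)germacra-1(10),4,11(13)-trien-12,8-olide, via trimethylammonium iodide 34 (not isolated)
Conditions: MeI (excess), THF, rt; evaporate; NaHCO3 (aq.)/EtOAc, rt
Reagents that add atoms: none
Why: Menshutkin quaternisation of the Mannich base and Hofmann-type E1cB loss of trimethylamine under bicarbonate unveil the C11=C13 exocyclic methylene, which removes the irrelevant C11 centre.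

Step 22
Reactants: 35 (1(10)E,4Z,7R,8S)-14-acetoxy-15-({2-[(PMB-oxy)methyl]prop-2-enoyl}oxy)germacra-1(10),4,11(13)-trien-12,8-olide
Product: 36 (1(10)E,4Z,7R,8S)-14-acetoxy-15-{[2-(hydroxymethyl)prop-2-enoyl]oxy}germacra-1(10),4,11(13)-trien-12,8-olide (target, CNP0126545.1)
Conditions: DDQ, CH2Cl2/pH 7 buffer, 0 °C → rt
Reagents that add atoms: none
Why: Oxidative cleavage of the PMB ether by DDQ frees the side-chain hydroxyl under neutral conditions that spare both esters and both Michael acceptors, and it is placed last because the oxidisable tertiary amine is then gone.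

**Compound list**
1 | but-2-yne-1,4-diol | OCC#CCO | starting material
2 | 4-[(tert-butyldiphenylsilyl)oxy]but-2-yn-1-ol | OCC#CCO[Si](c1ccccc1)(c1ccccc1)C(C)(C)C | intermediate
3 | sodium alkenylalanate (cyclic ate complex: Al bound to two 2-methoxyethoxy groups, the alkoxide oxygen and the distal alkene carbon) | COCCO[Al-]1(OCCOC)OCC=C1CO[Si](c1ccccc1)(c1ccccc1)C(C)(C)C.[Na+] | intermediate
4 | (2Z)-4-[(tert-butyldiphenylsilyl)oxy]-3-iodobut-2-en-1-ol | OC/C=C(\I)CO[Si](c1ccccc1)(c1ccccc1)C(C)(C)C | intermediate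
5 | tert-butyl{[(2Z)-2-iodo-4-(oxan-2-yloxy)but-2-en-1-yl]oxy}diphenylsilane | I/C(CO[Si](c1ccccc1)(c1ccccc1)C(C)(C)C)=C\COC1CCCCO1 | intermediate
6 | (R)-5-(hydroxymethyl)dihydrofuran-2(3H)-one | O=C1CC[C@H](CO)O1 | starting material
7 | [(2R)-5-oxooxolan-2-yl]methyl 4-methylbenzenesulfonate | O=C1CC[C@H](COS(=O)(=O)c2ccc(C)cc2)O1 | intermediate
8 | alkenyllithium from 5 (lithium in place of iodine, geometry retained) | [Li]/C(CO[Si](c1ccccc1)(c1ccccc1)C(C)(C)C)=C\COC1CCCCO1 | intermediate
9 | lithium dialkenylcuprate from 8 | [Li+].[Cu-](/C(CO[Si](c1ccccc1)(c1ccccc1)C(C)(C)C)=C\COC1CCCCO1)/C(CO[Si](c1ccccc1)(c1ccccc1)C(C)(C)C)=C\COC1CCCCO1 | intermediate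
10 | (5R)-5-[(2E)-2-{[(tert-butyldiphenylsilyl)oxy]methyl}-4-(oxan-2-yloxy)but-2-en-1-yl]oxolan-2-one | O=C1CC[C@H](C/C(CO[Si](c2ccccc2)(c2ccccc2)C(C)(C)C)=C\COC2CCCCO2)O1 | intermediate
11 | 3-(phenylselanyl) derivative of 10 (epimers at C3) | O=C1C([Se]c2ccccc2)C[C@H](C/C(CO[Si](c2ccccc2)(c2ccccc2)C(C)(C)C)=C\COC2CCCCO2)O1 | intermediate
12 | (5S)-5-[(2E)-2-{[(tert-butyldiphenylsilyl)oxy]methyl}-4-(oxan-2-yloxy)but-2-en-1-yl]furan-2(5H)-one | O=C1C=C[C@H](C/C(CO[Si](c2ccccc2)(c2ccccc2)C(C)(C)C)=C\COC2CCCCO2)O1 | intermediate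
13 | allylmagnesium bromide | C=CC[Mg]Br | starting material
14 | dimethylmethyleneammonium iodide | C=[N+](C)C.[I-] | starting material
15 | trimethylsilyl ketene acetal: (4R,5S)-4-allyl-5-(side chain as in 12)-2-(trimethylsilyloxy)-4,5-dihydrofuran | C=CC[C@@H]1C=C(O[Si](C)(C)C)O[C@H]1C/C(CO[Si](c2ccccc2)(c2ccccc2)C(C)(C)C)=C\COC2CCCCO2 | intermediate
16 | (3S,4R,5S)-5-[(2E)-2-{[(tert-butyldiphenylsilyl)oxy]methyl}-4-(oxan-2-yloxy)but-2-en-1-yl]-3-[(dimethylamino)methyl]-4-(prop-2-en-1-yl)oxolan-2-one | C=CC[C@@H]1[C@@H](CN(C)C)C(=O)O[C@H]1C/C(CO[Si](c2ccccc2)(c2ccccc2)C(C)(C)C)=C\COC2CCCCO2 | intermediate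
17 | (3S,4R,5S)-5-[(2E)-2-{[(tert-butyldiphenylsilyl)oxy]methyl}-4-hydroxybut-2-en-1-yl]-3-[(dimethylamino)methyl]-4-(prop-2-en-1-yl)oxolan-2-one | C=CC[C@@H]1[C@@H](CN(C)C)C(=O)O[C@H]1C/C(CO[Si](c2ccccc2)(c2ccccc2)C(C)(C)C)=C\CO | intermediate
18 | (3S,4R,5S)-5-[(2E)-4-bromo-2-{[(tert-butyldiphenylsilyl)oxy]methyl}but-2-en-1-yl]-3-[(dimethylamino)methyl]-4-(prop-2-en-1-yl)oxolan-2-one (as ammonium salt) | C=CC[C@@H]1[C@@H](CN(C)C)C(=O)O[C@H]1C/C(CO[Si](c2ccccc2)(c2ccccc2)C(C)(C)C)=C\CBr | intermediate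
19 | (3S,4R,5S)-5-[(2E)-2-{[(tert-butyldiphenylsilyl)oxy]methyl}-4-(phenylsulfonyl)but-2-en-1-yl]-3-[(dimethylamino)methyl]-4-(prop-2-en-1-yl)oxolan-2-one | C=CC[C@@H]1[C@@H](CN(C)C)C(=O)O[C@H]1C/C(CO[Si](c2ccccc2)(c2ccccc2)C(C)(C)C)=C\CS(=O)(=O)c2ccccc2 | intermediate
20 | 2-methylidenepropane-1,3-diol | C=C(CO)CO | starting material
21 | 2-{[(tert-butyldimethylsilyl)oxy]methyl}prop-2-en-1-ol | C=C(CO)CO[Si](C)(C)C(C)(C)C | intermediate
22 | 2-{[(tert-butyldimethylsilyl)oxy]methyl}prop-2-enal | C=C(C=O)CO[Si](C)(C)C(C)(C)C | intermediate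
23 | (3S,4R,5S)-4-[(2E)-4-{[tert-butyl(dimethyl)silyl]oxy}-3-formylbut-2-en-1-yl]-5-[(2E)-2-{[(tert-butyldiphenylsilyl)oxy]methyl}-4-(phenylsulfonyl)but-2-en-1-yl]-3-[(dimethylamino)methyl]oxolan-2-one | O=C/C(CO[Si](C)(C)C(C)(C)C)=C/C[C@@H]1[C@@H](CN(C)C)C(=O)O[C@H]1C/C(CO[Si](c2ccccc2)(c2ccccc2)C(C)(C)C)=C\CS(=O)(=O)c2ccccc2 | intermediate
24 | (3S,4R,5S)-4-[(2Z)-4-{[tert-butyl(dimethyl)silyl]oxy}-3-(hydroxymethyl)but-2-en-1-yl]-5-[(2E)-2-{[(tert-butyldiphenylsilyl)oxy]methyl}-4-(phenylsulfonyl)but-2-en-1-yl]-3-[(dimethylamino)methyl]oxolan-2-one | OC/C(CO[Si](C)(C)C(C)(C)C)=C/C[C@@H]1[C@@H](CN(C)C)C(=O)O[C@H]1C/C(CO[Si](c2ccccc2)(c2ccccc2)C(C)(C)C)=C\CS(=O)(=O)c2ccccc2 | intermediate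
25 | (3S,4R,5S)-4-[(2E)-3-(bromomethyl)-4-{[tert-butyl(dimethyl)silyl]oxy}but-2-en-1-yl]-5-[(2E)-2-{[(tert-butyldiphenylsilyl)oxy]methyl}-4-(phenylsulfonyl)but-2-en-1-yl]-3-[(dimethylamino)methyl]oxolan-2-one | BrC/C(CO[Si](C)(C)C(C)(C)C)=C/C[C@@H]1[C@@H](CN(C)C)C(=O)O[C@H]1C/C(CO[Si](c2ccccc2)(c2ccccc2)C(C)(C)C)=C\CS(=O)(=O)c2ccccc2 | intermediate
26 | (1(10)E,4Z,7R,8S,11S)-15-[(tert-butyldimethylsilyl)oxy]-14-[(tert-butyldiphenylsilyl)oxy]-13-(dimethylamino)-2-(phenylsulfonyl)germacra-1(10),4-dien-12,8-olide (epimers at C2) | CC(C)(C)[Si](C)(C)OC/C1=C\C[C@@H]2[C@@H](CN(C)C)C(=O)O[C@H]2C/C(CO[Si](c3ccccc3)(c3ccccc3)C(C)(C)C)=C\C(S(=O)(=O)c3ccccc3)C1 | intermediate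
27 | (1(10)E,4Z,7R,8S,11S)-15-[(tert-butyldimethylsilyl)oxy]-14-[(tert-butyldiphenylsilyl)oxy]-13-(dimethylamino)germacra-1(10),4-dien-12,8-olide | CC(C)(C)[Si](C)(C)OC/C1=C\C[C@@H]2[C@@H](CN(C)C)C(=O)O[C@H]2C/C(CO[Si](c3ccccc3)(c3ccccc3)C(C)(C)C)=C\CC1 | intermediate
28 | (1(10)E,4Z,7R,8S,11S)-14-[(tert-butyldiphenylsilyl)oxy]-13-(dimethylamino)-15-hydroxygermacra-1(10),4-dien-12,8-olide | OC/C1=C\C[C@@H]2[C@@H](CN(C)C)C(=O)O[C@H]2C/C(CO[Si](c3ccccc3)(c3ccccc3)C(C)(C)C)=C\CC1 | intermediate
29 | 2-(bromomethyl)prop-2-enoic acid | C=C(CBr)C(=O)O | starting material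
30 | 2-{[(4-methoxybenzyl)oxy]methyl}prop-2-enoic acid | COc1ccc(COCC(=C)C(=O)O)cc1 | intermediate
31 | (1(10)E,4Z,7R,8S,11S)-14-[(tert-butyldiphenylsilyl)oxy]-13-(dimethylamino)-15-[(2-{[(4-methoxybenzyl)oxy]methyl}prop-2-enoyl)oxy]germacra-1(10),4-dien-12,8-olide | COc1ccc(COCC(=C)C(=O)OC/C2=C\C[C@@H]3[C@@H](CN(C)C)C(=O)O[C@H]3C/C(CO[Si](c4ccccc4)(c4ccccc4)C(C)(C)C)=C\CC2)cc1 | intermediate
32 | 14-hydroxy analogue of 31 | COc1ccc(COCC(=C)C(=O)OC/C2=C\C[C@@H]3[C@@H](CN(C)C)C(=O)O[C@H]3C/C(CO)=C\CC2)cc1 | intermediate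
33 | (1(10)E,4Z,7R,8S,11S)-14-acetoxy-13-(dimethylamino)-15-[(2-{[(4-methoxybenzyl)oxy]methyl}prop-2-enoyl)oxy]germacra-1(10),4-dien-12,8-olide | COc1ccc(COCC(=C)C(=O)OC/C2=C\C[C@@H]3[C@@H](CN(C)C)C(=O)O[C@H]3C/C(COC(C)=O)=C\CC2)cc1 | intermediate
34 | N,N,N-trimethylammonium iodide of 33 | COc1ccc(COCC(=C)C(=O)OC/C2=C\C[C@@H]3[C@@H](C[N+](C)(C)C)C(=O)O[C@H]3C/C(COC(C)=O)=C\CC2)cc1.[I-] | intermediate
35 | (1(10)E,4Z,7R,8S)-14-acetoxy-15-[(2-{[(4-methoxybenzyl)oxy]methyl}prop-2-enoyl)oxy]germacra-1(10),4,11(13)-trien-12,8-olide | COc1ccc(COCC(=C)C(=O)OC/C2=C\C[C@@H]3C(=C)C(=O)O[C@H]3C/C(COC(C)=O)=C\CC2)cc1 | intermediate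
36 | (1(10)E,4Z,7R,8S)-14-acetoxy-15-{[2-(hydroxymethyl)prop-2-enoyl]oxy}germacra-1(10),4,11(13)-trien-12,8-olide (CNP0126545.1) | C=C(CO)C(=O)OC/C1=C\C[C@@H]2C(=C)C(=O)O[C@H]2C/C(COC(C)=O)=C\CC1 | target

**Step count**
Total: 22 steps. Longest linear sequence: 18 steps (1 → 2 → 4 → 5 → 10 → 12 → 16 → 17 → 19 → 23 → 24 → 25 → 26 → 27 → 28 → 31 → 33 → 35 → 36).

**Steps most likely to fail**

Step 15 (ring closure). Several processes compete with the ten-membered ring closure at the dilution it needs: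
- the C2 carbanion may add to the lactone carbonyl through a seven-membered transition state;
- it may expel the C14 silanolate by 1,4-elimination;
- it may couple intermolecularly;
- the free dimethylamino group may be alkylated by the allylic bromide.

The fallback closes the same C2–C3 bond without a carbanion, by reductive allyl–allyl coupling. It sets out from 17. Cross-metathesis with 22 under the conditions of step 12 should give the hydroxy enal F1, Luche reduction the diol F2, and MsCl/2,4,6-trimethylpyridine/LiBr the bis(allylic bromide) F3. Slow addition of F3 to Ni(cod)2 (zerovalent nickel) in N-methylpyrrolidone at 50 °C should join the two primary allylic carbons through a bis(π-allyl)nickel intermediate. The route is rejoined at 27, so that 19, 23–26 and the desulfonylation are bypassed. Partial loss of alkene geometry in the π-allyl intermediates is the expected price.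

Step 16 (desulfonylation). The allyl anion formed on electron transfer may be protonated at C10 instead of C2 (double-bond migration), may lose its geometry, or may expel the C14 silanolate to give a diene. The fallback replaces electron transfer by π-allyl chemistry and sets out from 26. Pd(PPh3)4 (zerovalent palladium) with NaBH4 in THF/i-PrOH at 0 °C should ionise the allylic sulfone and deliver hydride to the less substituted terminus C2. The borane set free is expected to be captured by the dimethylamino group, giving the amine–borane F4. F4 is decomplexed with 1,4-diazabicyclo[2.2.2]octane in toluene at 60 °C, which returns to 27.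

Step 12 (cross-metathesis). Turnover may be slow with the hindered, electron-poor 1,1-disubstituted aldehyde; 19 may homodimerise; the catalyst may decompose if the amine is not fully protonated; and control of the C4=C5 geometry may be incomplete. The fallback uses an electron-neutral partner and corrects the geometry afterwards. It sets out from 19 (as its methanesulfonate salt), which is metathesised with the allylic alcohol 21 using the same catalyst; this should give the allylic alcohol F5 as a mixture of C4=C5 isomers. MnO2 then gives an enal mixture that contains the (2Z)-enal F6. A catalytic amount of iodine in CH2Cl2 should equilibrate it to the thermodynamically preferred (E)-enal, and the route is rejoined at 23.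

**Further compounds**
F1 | step 15 | (3S,4R,5S)-4-[(2E)-4-{[tert-butyl(dimethyl)silyl]oxy}-3-formylbut-2-en-1-yl]-5-[(2E)-2-{[(tert-butyldiphenylsilyl)oxy]methyl}-4-hydroxybut-2-en-1-yl]-3-[(dimethylamino)methyl]oxolan-2-one | O=C/C(CO[Si](C)(C)C(C)(C)C)=C/C[C@@H]1[C@@H](CN(C)C)C(=O)O[C@H]1C/C(CO[Si](c2ccccc2)(c2ccccc2)C(C)(C)C)=C\CO
F2 | step 15 | (3S,4R,5S)-4-[(2Z)-4-{[tert-butyl(dimethyl)silyl]oxy}-3-(hydroxymethyl)but-2-en-1-yl]-5-[(2E)-2-{[(tert-butyldiphenylsilyl)oxy]methyl}-4-hydroxybut-2-en-1-yl]-3-[(dimethylamino)methyl]oxolan-2-one | OC/C(CO[Si](C)(C)C(C)(C)C)=C/C[C@@H]1[C@@H](CN(C)C)C(=O)O[C@H]1C/C(CO[Si](c2ccccc2)(c2ccccc2)C(C)(C)C)=C\CO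
F3 | step 15 | (3S,4R,5S)-5-[(2E)-4-bromo-2-{[(tert-butyldiphenylsilyl)oxy]methyl}but-2-en-1-yl]-4-[(2E)-3-(bromomethyl)-4-{[tert-butyl(dimethyl)silyl]oxy}but-2-en-1-yl]-3-[(dimethylamino)methyl]oxolan-2-one | BrC/C(CO[Si](C)(C)C(C)(C)C)=C/C[C@@H]1[C@@H](CN(C)C)C(=O)O[C@H]1C/C(CO[Si](c2ccccc2)(c2ccccc2)C(C)(C)C)=C\CBr
F4 | step 16 | amine–borane complex of 27 (BH3 on the dimethylamino nitrogen) | CC(C)(C)[Si](C)(C)OC/C1=C\C[C@@H]2[C@@H](C[N+](C)(C)[BH3-])C(=O)O[C@H]2C/C(CO[Si](c3ccccc3)(c3ccccc3)C(C)(C)C)=C\CC1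
F5 | step 12 | allylic alcohol 24 as a mixture of C4=C5 geometric isomers | OCC(CO[Si](C)(C)C(C)(C)C)=CC[C@@H]1[C@@H](CN(C)C)C(=O)O[C@H]1C/C(CO[Si](c2ccccc2)(c2ccccc2)C(C)(C)C)=C\CS(=O)(=O)c2ccccc2
F6 | step 12 | (2Z)-enal isomer of 23 (formyl group cis to C6) | O=C/C(CO[Si](C)(C)C(C)(C)C)=C\C[C@@H]1[C@@H](CN(C)C)C(=O)O[C@H]1C/C(CO[Si](c2ccccc2)(c2ccccc2)C(C)(C)C)=C\CS(=O)(=O)c2ccccc2
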